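All runs are calculated for substances that don't exist; noise was put on by code.

The share of target cannot be a fixed property of these reactants. Summed over the grey, red and violet runs, the side product stands to the target as 0.101 at 8.00 h but as 0.295 at 20.0 h.

| flask | substrate | partner | free catalyst | remark | time |
|---|---|---|---|---|---|
| grey | 0.44 M | 2.5 equiv | 10 mol% | run made earlier |  |
| red | 0.44 M | 3.5 equiv | 10 mol% | run made earlier |  |
| violet | 0.44 M | 5.5 equiv | 10 mol% | run made earlier |  |
| amber | 0.44 M | 2.5 equiv | 5 mol% | run made earlier |  |
| north-east | 0.44 M | 2.50 equiv | 10 mol% | a tube with plug flow, the mixed feed as stated, residence time 30 h | 30 h |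
| north | 0.44 M | 2.50 equiv | 10 mol% | a single well-mixed tank run continuously and read at steady state, 30 h in it on average |  |
| north-west | 0.44 M (fed, over 30.0 h) | 2.50 equiv | 10 mol% | a stirred flask in which substrate is dosed at a steady rate over 30.0 h without added volume, worked up at 30 h | 30 h |
| south | 0.44 M | 2.50 equiv | 10 mol% | everything together in a closed stirred flask, run for 30 h | 30 h |

| run | time / h | target / % | side product / % | substrate / % |
|---|---|---|---|---|
| grey | 1.33 | 0 | 0 | 93.8 |
| grey | 2.00 | 0.8 | 0 | 92.2 |
| grey | 3.00 | 1.0 | 0 | 92.2 |
| grey | 5.00 | 2.8 | 0 | 90.0 |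
| grey | 8.00 | 5.8 | 1.1 | 87.9 |
| grey | 12.0 | 7.3 | 0.9 | 85.9 |
| grey | 20.0 | 11.3 | 2.3 | 80.8 |
| red | 2.50 | 1.5 | 0.2 | 91.7 |
| red | 5.00 | 2.8 | 0.1 | 90.0 |
| red | 8.00 | 4.5 | 0.5 | 87.0 |
| red | 10.0 | 6.4 | 1.4 | 86.6 |
| red | 12.0 | 7.4 | 1.7 | 84.7 |
| red | 15.0 | 9.6 | 0.9 | 82.7 |
| red | 20.0 | 11.3 | 3.8 | 80.4 |
| violet | 2.50 | 0.4 | 0.5 | 91.0 |
| violet | 5.00 | 3.9 | 0 | 88.4 |
| violet | 8.00 | 5.6 | 0 | 87.3 |
| violet | 10.0 | 7.1 | 0.8 | 86.4 |
| violet | 12.0 | 8.4 | 2.1 | 85.5 |
| violet | 15.0 | 10.9 | 2.3 | 83.8 |
| violet | 20.0 | 12.6 | 4.3 | 80.1 |
| amber | 1.33 | 0 | 0.2 | 96.5 |
| amber | 2.50 | 0.5 | 0 | 97.4 |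
| amber | 5.00 | 0.9 | 0 | 95.2 |
| amber | 10.0 | 3.8 | 0.7 | 92.7 |
| amber | 20.0 | 5.5 | 2.9 | 88.8 |

(standard deviation of a reading: 0.5 percentage points)

- a species is counted by the substrate in it: one side product counts as two
- the stated concentrations are those of everything mixed, before any reaction; amounts are the same in each set-up
- the feed brings no volume worth counting
- the earlier runs were made in a closed, stirred flask
- a reading or a percentage of target counts all its forms, free or not

* the set-up with the highest share of target in all that became target or side product, at the outlet or at the end ("none" if the first two lie within 2 percentage points) (north-east / north / north-west / south / none)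
* share of target in all that became target or side product, at the outlet or at the end, north-east
* share of target in all that became target or side product, at the outlet or at the end, north
* share of target in all that became target or side product, at the outlet or at the end, north-west
* share of target in all that became target or side product, at the outlet or at the end, south

So we follow one molecule of target and suppose, as in what the field calls a series reaction, that it has a steady chance per hour of ending in side product. The time constant of that chance is the capture time θ, and the rule is that the ratio ρ of side product to target equals the mean age of the target present divided by θ. With steady birth in a closed flask the mean age is half the elapsed time, so the 20.0 h ratio gives θ = 33.8 h.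

The first objection is that side product might simply form beside target, but then ρ would stay at 0.295 at 8.00 h, whereas the rule gives 0.118 and the reading is 0.101, so age stands. The second is worse: amber shows 0.527 at 20.0 h, more than 0.295, so θ shifts with loading, and we use it at 10 mol% alone, the loading of all the set-ups asked about.

South and the tube, where every element ages 30 h, then give 69.3%. In the tank the mean age is the full 30 h, giving 53.0%. But substrate sits lower there, and scaling θ by the readings 85.9% and 80.8% raises this only to 54.5%. In the dosed flask substrate climbs from nil, so ρ falls to a third of 30.0 h over θ, or 77.2%. If birth follows substrate it falls to a quarter, or 81.8%, and the runs cannot separate these, so we commit to that range.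

The forecast says 79%, 81%, 90% and 79% for north-east, north, north-west and south, with north-west best, taking side product as “uncatalysed and second order in substrate”. It stands above us on all four and puts the tank above the flask, where we put it below.

The set-ups give 68.4% in north-east, 59.6% in north, 82.9% in north-west and 68.4% in south, so north-west is best, and north lies lower than south by 8.8 percentage points.

    substrate + free catalyst → catalyst intermediate A (k = 4.20 × 10⁻⁴ M⁻¹ s⁻¹)
    partner + catalyst intermediate A → catalyst intermediate B (k = 1.70 × 10⁻⁴ M⁻¹ s⁻¹)
    catalyst intermediate B → free catalyst + target (k = 4.10 × 10⁻⁵ s⁻¹)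
    free catalyst + target ⇌ idle complex, settled at all times (K = 210 M⁻¹)
    partner → decomposed reagent (k = 8.70 × 10⁻⁷ s⁻¹)
    substrate + target → side product (k = 1.80 × 10⁻⁵ M⁻¹ s⁻¹)

North-west ends with 11.5% target and 82.1% substrate. Left until 300 h, north-west stands at 25.8%, which makes ρ = 2.88, and read through the rule with θ this is a mean age of 97.3 h for its target, about a third of that time.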